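The disconnection is the side-chain bond C2′–C3′, between the acetoxy-bearing carbinol carbon (homobenzylic to the resorcylate ring) and the first methylene of the unbranched ω-hydroxyundecyl chain. The key step exploits the acetate on O–C2′ that the target already carries: a racemic 1-bromoalkyl acetate, made in the flask from an arylacetaldehyde and acetyl bromide, is coupled with a terminal olefin (benzyl undec-10-enyl ether) under chiral nickel hydride catalysis. In one operation this forms the C–C bond, sets the (R) centre stereoconvergently from both bromide enantiomers and keeps the acetate in place. Phenols, acid and primary alcohol travel as benzyl groups, removed together by a final hydrogenolysis.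

Key step: step 4

Remark: side-chain carbons are numbered C1′ (benzylic CH2) to C13′ (CH2OH). The sense of induction of the nickel/bis(oxazoline) catalyst on this substrate is assumed to be fixed by the ligand antipode, which a pilot coupling assigns so that the (R)-acetate results; both antipodes are available.

Step 1
Reactants: 1 orsellinic acid (2,4-dihydroxy-6-methylbenzoic acid)
Product: 2 benzyl 2,4-bis(benzyloxy)-6-methylbenzoate
Conditions: BnBr (3.5 equiv), K2CO3 (4 equiv), TBAI (cat.), DMF, rt → 60 °C
Reagents that add atoms: benzyl bromide BrCc1ccccc1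
Why: Williamson-type SN2 alkylation of the carboxylate (first, at rt, which also blocks decarboxylation) and of both phenoxides, the hydrogen-bonded ortho phenol needing the warm-up.

Step 2
Reactants: 2 benzyl 2,4-bis(benzyloxy)-6-methylbenzoate
Product: 5 benzyl 2,4-bis(benzyloxy)-6-(2-oxoethyl)benzoate, via benzylic organolithium 3 (not isolated), via lithium hemiaminolate 4 (not isolated)
Conditions: LDA (commercial solution, 1.2 equiv), THF, −78 °C (2 added to the base); DMF (3 equiv), −78 °C; AcOH quench at −78 °C, then pH 7 buffer
Reagents that add atoms: N,N-dimethylformamide CN(C)C=O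
Why: Lateral lithiation of the o-toluate (the ortho ester stabilises the benzylic anion as an extended enolate) followed by formylation with DMF should give a tetrahedral hemiaminolate that keeps the enolisable arylacetaldehyde masked until the cold acidic quench, while the doubly ortho-substituted ester resists self-condensation.

Step 3
Reactants: 6 undec-10-en-1-ol
Product: 8 benzyl undec-10-enyl ether (11-(benzyloxy)undec-1-ene), via sodium alkoxide 7 (not isolated)
Conditions: NaH (1.2 equiv), THF/DMF, 0 °C; BnBr (1.1 equiv), TBAI (cat.), 0 °C → rt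
Reagents that add atoms: benzyl bromide BrCc1ccccc1
Why: Williamson ether synthesis on a primary alkoxide, which masks the hydroxyl that would otherwise attack the 1-bromoalkyl acetate in step 4.

Step 4
Reactants: 5 benzyl 2,4-bis(benzyloxy)-6-(2-oxoethyl)benzoate, 8 benzyl undec-10-enyl ether
Product: 10 benzyl 2-[(2R)-2-acetoxy-13-(benzyloxy)tridecyl]-4,6-bis(benzyloxy)benzoate, via racemic bromo acetate 9 (not isolated)
Conditions: (i) AcBr (1.0 equiv), minimal CH2Cl2, −10 °C → rt, used directly; (ii) 8 (1.5 equiv), NiBr2·glyme (10 mol %), chiral bis(oxazoline) L* (12 mol %), (EtO)3SiH (2 equiv), K3PO4·H2O (2 equiv), Et2O/DMA, rt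
Reagents that add atoms: acetyl bromide CC(=O)Br
Why: Acetyl bromide adds across the C=O of 5 to give the racemic 1-bromoalkyl acetate 9; an L*Ni–H species formed from the nickel bromide, the silane and the phosphate inserts the terminal C=C of 8 in the anti-Markovnikov sense, nickel abstracts bromine from either enantiomer of 9 to give one planar α-acetoxyalkyl radical, and radical capture followed by reductive elimination at the chiral nickel centre forms the C2′–C3′ bond. The closest known reaction type is the nickel-hydride-catalysed enantioconvergent hydroalkylation of terminal olefins with racemic 1-bromoalkyl esters, including its one-pot aldehyde/acyl bromide/olefin/hydrosilane form. No ring is closed. The new stereocentre C2′ is set by the chiral bis(oxazoline) ligand on nickel (catalyst control, aided by coordination of the acetate carbonyl), and because the configuration of 9 is erased at the radical stage both enantiomers should converge on the (R)-acetate. The step needs linear regioselectivity, which the monosubstituted olefin secures through the primary alkylnickel, and chemoselectivity for the weak, acyloxy-activated C–Br bond over the benzyl C–O bonds and the hindered ester, which room temperature and the mild silane secure. The acetate of the target thus serves as the activating group itself, so no acylation of a lactonisation-prone hydroxy ester is needed.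

Step 5
Reactants: 10 benzyl 2-[(2R)-2-acetoxy-13-(benzyloxy)tridecyl]-4,6-bis(benzyloxy)benzoate
Product: 11 2-[(2R)-2-acetoxy-13-hydroxytridecyl]-4,6-dihydroxybenzoic acid
Conditions: H2 (1 atm), 10% Pd/C, EtOAc/THF, rt; filtration and evaporation below 30 °C
Reagents that add atoms: none
Why: Catalytic hydrogenolysis should cleave the two aryl benzyl ethers, the benzyl ester and the alkyl benzyl ether under neutral conditions, while the homobenzylic (not benzylic) C2′–OAc bond and the stereocentre stay untouched and neither base nor acid is present to trigger acetate loss or lactonisation.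

Compound list
1 | orsellinic acid (2,4-dihydroxy-6-methylbenzoic acid) | Cc1cc(O)cc(O)c1C(=O)O | starting material
2 | benzyl 2,4-bis(benzyloxy)-6-methylbenzoate | Cc1cc(OCc2ccccc2)cc(OCc2ccccc2)c1C(=O)OCc1ccccc1 | intermediate
3 | benzylic organolithium of 2 (formed in the flask, not isolated) | [Li]Cc1cc(OCc2ccccc2)cc(OCc2ccccc2)c1C(=O)OCc1ccccc1 | intermediate
4 | lithium hemiaminolate from 3 and DMF (racemic, not isolated) | [Li]OC(N(C)C)Cc1cc(OCc2ccccc2)cc(OCc2ccccc2)c1C(=O)OCc1ccccc1 | intermediate
5 | benzyl 2,4-bis(benzyloxy)-6-(2-oxoethyl)benzoate | O=CCc1cc(OCc2ccccc2)cc(OCc2ccccc2)c1C(=O)OCc1ccccc1 | intermediate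
6 | undec-10-en-1-ol | OCCCCCCCCCC=C | starting material
7 | sodium undec-10-en-1-olate (not isolated) | [Na+].[O-]CCCCCCCCCC=C | intermediate
8 | benzyl undec-10-enyl ether (11-(benzyloxy)undec-1-ene) | C=CCCCCCCCCCOCc1ccccc1 | intermediate
9 | benzyl 2-(2-acetoxy-2-bromoethyl)-4,6-bis(benzyloxy)benzoate (racemic, not isolated) | CC(=O)OC(Br)Cc1cc(OCc2ccccc2)cc(OCc2ccccc2)c1C(=O)OCc1ccccc1 | intermediate
10 | benzyl 2-[(2R)-2-acetoxy-13-(benzyloxy)tridecyl]-4,6-bis(benzyloxy)benzoate | CC(=O)O[C@H](CCCCCCCCCCCOCc1ccccc1)Cc1cc(OCc2ccccc2)cc(OCc2ccccc2)c1C(=O)OCc1ccccc1 | intermediate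
11 | 2-[(2R)-2-acetoxy-13-hydroxytridecyl]-4,6-dihydroxybenzoic acid | CC(=O)O[C@H](CCCCCCCCCCCO)Cc1cc(O)cc(O)c1C(=O)O | target

Total step count: 5. Longest linear sequence: 4 (steps 1, 2, 4, 5).

Steps most likely to fail

1. Step 4. Three things may go wrong:
- The carbonyl oxygen of the ortho benzyl ester may participate at the ionising C–Br carbon while the bromo acetate forms, with loss of the benzyl group and closure to a cyclic acylal.
- Phosphate may eliminate HBr to the aryl-conjugated enol acetate.
- Enantiocontrol may be insufficient for a small acetate with a homobenzylic substituent.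

The fallback sets out from 5 and comes back at 11. Aldehyde 5 would be allylated with (+)-B-allyldiisopinocampheylborane (from (+)-Ipc2BOMe and allylmagnesium bromide, Et2O, −78 °C, non-basic ethanolamine work-up). This reagent-controlled Brown allylboration forms the same C2′–C3′ bond and is expected, by its established Re-face preference, to give benzyl 2,4-bis(benzyloxy)-6-[(2R)-2-hydroxypent-4-en-1-yl]benzoate F1. Prompt acetylation (Ac2O, pyridine, DMAP, 0 °C) would give benzyl 2-[(2R)-2-acetoxypent-4-en-1-yl]-4,6-bis(benzyloxy)benzoate F2. Cross-metathesis with commercial dec-9-en-1-ol (excess, Grubbs second-generation catalyst, CH2Cl2, 40 °C) would give benzyl 2-[(2R,4E)-2-acetoxy-13-hydroxytridec-4-en-1-yl]-4,6-bis(benzyloxy)benzoate F3, whose olefin geometry is of no consequence. The conditions of step 5 would then saturate the olefin and remove the three benzyl groups to reach 11.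

2. Step 2. The benzylic anion may condense with the ester of a second molecule, the hemiaminolate oxygen may attack the ortho ester with loss of benzyl alcohol, or the aldehyde may enolise and cyclise towards an isocoumarin during work-up or chromatography.

The fallback sets out from 2 and comes back at 5. The same lateral lithiation (LDA, 2.2 equiv, THF, −78 °C) would be quenched with CO2 to give [3,5-bis(benzyloxy)-2-(benzyloxycarbonyl)phenyl]acetic acid F4. Chemoselective reduction of the carboxylic acid with BH3·THF (0 °C → rt), which spares the hindered benzyl ester, would give benzyl 2,4-bis(benzyloxy)-6-(2-hydroxyethyl)benzoate F5. Immediate oxidation with Dess–Martin periodinane (NaHCO3, CH2Cl2, 0 °C) would release aldehyde 5 under neutral conditions.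

3. Step 5. Hydrogenolysis of the aliphatic benzyl ether may be slow. The long exposure that it forces would leave the liberated salicylic-type acid in contact with the catalyst and allow acid-promoted loss of the acetate with lactonisation, or decarboxylation.

The fallback sets out from 6 (with 5) and comes back at 11. Alcohol 6 would be silylated (TBSCl, imidazole, DMF) to tert-butyl(dimethyl)(undec-10-en-1-yloxy)silane F6. F6 would replace 8 in the conditions of step 4 (5, AcBr, then the nickel system, via 9) to give benzyl 2-[(2R)-2-acetoxy-13-(tert-butyldimethylsilyloxy)tridecyl]-4,6-bis(benzyloxy)benzoate F7. Buffered HF·pyridine (THF/pyridine, 0 °C) would free the primary alcohol as benzyl 2-[(2R)-2-acetoxy-13-hydroxytridecyl]-4,6-bis(benzyloxy)benzoate F8. Only the fast-cleaving aryl benzyl ethers and the benzyl ester would then remain for a brief hydrogenolysis (H2, Pd/C, EtOAc, rt) to 11.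

Further compounds
F1 | step 4 | benzyl 2,4-bis(benzyloxy)-6-[(2R)-2-hydroxypent-4-en-1-yl]benzoate | O[C@H](CC=C)Cc1cc(OCc2ccccc2)cc(OCc2ccccc2)c1C(=O)OCc1ccccc1
F2 | step 4 | benzyl 2-[(2R)-2-acetoxypent-4-en-1-yl]-4,6-bis(benzyloxy)benzoate | CC(=O)O[C@H](CC=C)Cc1cc(OCc2ccccc2)cc(OCc2ccccc2)c1C(=O)OCc1ccccc1
F3 | step 4 | benzyl 2-[(2R,4E)-2-acetoxy-13-hydroxytridec-4-en-1-yl]-4,6-bis(benzyloxy)benzoate | CC(=O)O[C@H](C/C=C/CCCCCCCCO)Cc1cc(OCc2ccccc2)cc(OCc2ccccc2)c1C(=O)OCc1ccccc1
F4 | step 2 | [3,5-bis(benzyloxy)-2-(benzyloxycarbonyl)phenyl]acetic acid | OC(=O)Cc1cc(OCc2ccccc2)cc(OCc2ccccc2)c1C(=O)OCc1ccccc1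
F5 | step 2 | benzyl 2,4-bis(benzyloxy)-6-(2-hydroxyethyl)benzoate | OCCc1cc(OCc2ccccc2)cc(OCc2ccccc2)c1C(=O)OCc1ccccc1
F6 | step 5 | tert-butyl(dimethyl)(undec-10-en-1-yloxy)silane | C=CCCCCCCCCCO[Si](C)(C)C(C)(C)C
F7 | step 5 | benzyl 2-[(2R)-2-acetoxy-13-(tert-butyldimethylsilyloxy)tridecyl]-4,6-bis(benzyloxy)benzoate | CC(=O)O[C@H](CCCCCCCCCCCO[Si](C)(C)C(C)(C)C)Cc1cc(OCc2ccccc2)cc(OCc2ccccc2)c1C(=O)OCc1ccccc1
F8 | step 5 | benzyl 2-[(2R)-2-acetoxy-13-hydroxytridecyl]-4,6-bis(benzyloxy)benzoate | CC(=O)O[C@H](CCCCCCCCCCCO)Cc1cc(OCc2ccccc2)cc(OCc2ccccc2)c1C(=O)OCc1ccccc1
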